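The route rests on closing ring C of the upper (epiafzelechin) unit at its aryl ether bond O1–C8a by intramolecular SNAr of a C2 alkoxide on a fluoroarene. The step exploits the phloroglucinol pattern of ring A: O5 and O7 sit meta to C8a, so they do not deactivate fluoride displacement. The precursor is an acyclic cis-epoxy alcohol whose oxirane ties O3 to C4; this forbids five-ring closure through O3 and leaves C2 untouched. The labile 3,4-epoxyflavan is trapped in the same flask as its C4 2-ethoxyethyl ether, which C8 of benzylated epicatechin then displaces to forge the 4β→8 bond. Double galloylation and hydrogenolysis finish the synthesis.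

Key step: step 7

Remark: the SMILES is read as epiafzelechin 3-O-gallate-(4β→8)-epicatechin 3-O-gallate, upper unit 2R,3R,4R (2,3-cis, 3,4-trans), lower unit 2R,3R.

Step 1
Reactants: 1 1,3,5-trifluorobenzene
Product: 2 1,3-bis(benzyloxy)-5-fluorobenzene
Conditions: BnOH (2.1 equiv), NaH (2.1 equiv), NMP, 0 → 80 °C
Reagents that add atoms: benzyl alcohol, OCc1ccccc1
Why: Two successive SNAr displacements of fluoride by benzyloxide should stop at the bis-ether, because each benzyloxy group is less activating than the fluorine it replaces and the alkoxide is limited to two equivalents.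

Step 2
Reactants: 2 1,3-bis(benzyloxy)-5-fluorobenzene
Product: 4 2,4-bis(benzyloxy)-6-fluorobenzaldehyde, via aryllithium 3 (not isolated)
Conditions: n-BuLi, THF, −78 °C; DMF, −78 → 0 °C
Reagents that add atoms: N,N-dimethylformamide, CN(C)C=O
Why: Directed ortho-metalation should occur at the C–H flanked by fluorine and a benzyloxy group, the most acidic ring position, and the aryllithium is formylated by DMF at −78 °C before it can lose LiF.

Step 3
Reactants: 4 2,4-bis(benzyloxy)-6-fluorobenzaldehyde
Product: 5 1,5-bis(benzyloxy)-2-ethynyl-3-fluorobenzene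
Conditions: TMSCHN2, n-BuLi, THF, −78 °C → rt
Reagents that add atoms: trimethylsilyldiazomethane, C[Si](C)(C)C=[N+]=[N-]
Why: Colvin rearrangement, in which lithiated trimethylsilyldiazomethane adds to the aldehyde, Peterson-type loss of silanolate gives a diazoalkene that expels N2, and a 1,2-shift in the alkylidene carbene gives the terminal alkyne under non-nucleophilic conditions that spare the ortho fluoride.

Step 4
Reactants: 5 1,5-bis(benzyloxy)-2-ethynyl-3-fluorobenzene (1.2 equiv), 6 4-(benzyloxy)benzaldehyde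
Product: 8 (R)-3-[2,4-bis(benzyloxy)-6-fluorophenyl]-1-[4-(benzyloxy)phenyl]prop-2-yn-1-ol, via alkynylzinc 7 (not isolated)
Conditions: Et2Zn, toluene, reflux; then (S)-BINOL (20 mol%), Ti(OiPr)4 (50 mol%), aldehyde, CH2Cl2, rt
Reagents that add atoms: none
Why: Catalytic asymmetric alkynylzinc addition to an aromatic aldehyde under BINOL–Ti(OiPr)4 control should set the carbinol centre (the later C2) by face selection of the titanium-bound aldehyde; (S)-BINOL is expected to give R by analogy with its dialkylzinc additions, and the antipodal ligand is used should the sense prove opposite.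

Step 5
Reactants: 8 (R)-propargylic alcohol
Product: 9 (S,Z)-3-[2,4-bis(benzyloxy)-6-fluorophenyl]-1-[4-(benzyloxy)phenyl]prop-2-en-1-ol
Conditions: H2 (1 atm), Pd/CaCO3 poisoned with Pb(OAc)2 (Lindlar catalyst), quinoline, EtOAc, rt
Reagents that add atoms: none
Why: Syn-semihydrogenation of the alkyne on lead-poisoned palladium should give the Z-alkene without touching the benzyl ethers, the aryl fluoride or the stereocentre (its descriptor changes from R to S only through the CIP ranking).

Step 6
Reactants: 9 (S,Z)-allylic alcohol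
Product: 10 (R)-[4-(benzyloxy)phenyl]{(2S,3R)-3-[2,4-bis(benzyloxy)-6-fluorophenyl]oxiran-2-yl}methanol (threo; cis-oxirane)
Conditions: DMDO (acetone solution, 1.2 equiv), CH2Cl2, −20 °C
Reagents that add atoms: dimethyldioxirane, CC1(C)OO1
Why: Hydroxyl-directed (Henbest-type) epoxidation, in which 1,3-allylic strain places the carbinol hydrogen in the alkene plane and the hydrogen-bonded dioxirane attacks the face syn to the hydroxyl, should set both oxirane carbons (the later C3 and C4) as the threo cis-epoxide, while the neutral oxidant avoids acid opening of the electron-rich benzylic oxirane.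

Step 7
Reactants: 10 threo cis-epoxy alcohol
Product: 13 (2R,3R,4S)-5,7-bis(benzyloxy)-2-[4-(benzyloxy)phenyl]-4-(2-ethoxyethoxy)chroman-3-ol, via potassium alkoxide 11 (not isolated), via epoxyflavan 12 (not isolated)
Conditions: KH (1.1 equiv), 18-crown-6 (0.2 equiv), DMF, 0 → 40 °C; then CH2Cl2, 2-ethoxyethanol (10 equiv), CSA (0.3 equiv), 0 °C
Reagents that add atoms: 2-ethoxyethanol, CCOCCO
Why: KH gives alkoxide 11, whose oxygen adds to the fluorine-bearing carbon (the later C8a) to form a Meisenheimer complex that expels fluoride (addition–elimination SNAr), and the acid-labile epoxyflavan 12 so formed is opened at benzylic C4 by 2-ethoxyethanol under CSA catalysis in the same flask. The closest known reaction types are the intramolecular SNAr etherification of fluoroarenes by alkoxides to chromans and the acid-catalysed alcoholysis of benzylic oxiranes. Ring C closes in a 6-exo-trig mode on the arene, helped by the cis-oxirane, which holds carbinol and fluoroarene on the same side. C2 and C3 keep their configuration because their C–O bonds are never broken, and the only new centre, C4, is set by attack of the alcohol anti to the oxirane oxygen and to the 2-aryl group (3,4-trans), a centre that the following coupling ionises again. The selectivity needed is six-ring closure through O1 over five-ring closure through O3 and over base opening of the oxirane; O3 is locked in the oxirane, and the reversible Payne isomer carries its alkoxide on C4, which cannot reach C8a. The negative charge of the complex sits on C8, C6 and C4a, never on the benzyloxy-bearing C5 and C7, so the two ether groups assist inductively and do not deactivate.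

Step 8
Reactants: 14 (−)-epicatechin
Product: 15 5,7,3',4'-tetra-O-benzyl-(−)-epicatechin
Conditions: BnBr (4.4 equiv), K2CO3, DMF, 0 °C → rt, Ar
Reagents that add atoms: benzyl bromide, BrCc1ccccc1
Why: Williamson etherification of the four phenoxides (the aliphatic 3-OH is not deprotonated by K2CO3) should give the tetrabenzyl ether, with low temperature and inert gas guarding against C2 epimerisation and oxidation.

Step 9
Reactants: 13 (2R,3R,4S)-4-(2-ethoxyethoxy)flavan-3-ol tribenzyl ether, 15 5,7,3',4'-tetra-O-benzyl-(−)-epicatechin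
Product: 16 5,7,4'-tri-O-benzylepiafzelechin-(4β→8)-5,7,3',4'-tetra-O-benzylepicatechin (upper unit 2R,3R,4R; lower unit 2R,3R; both 3-OH free)
Conditions: TMSOTf (0.1 equiv), CH2Cl2, −78 → −40 °C, nucleophile in threefold excess (recovered)
Reagents that add atoms: none
Why: Lewis acid-catalysed interflavan Friedel–Crafts condensation, in which TMSOTf ionises the C4 ether (2-ethoxyethanol leaves) to a benzylic cation stabilised by O1, O5 and O7 of ring A, and C8 of the epicatechin ether (its most nucleophilic carbon, between O7 and O1) attacks the face anti to the 3-hydroxyl and the 2-aryl group, should set C4 as 4β (3,4-trans), while the excess nucleophile suppresses oligomerisation.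

Step 10
Reactants: 16 dimer diol, 17 3,4,5-tris(benzyloxy)benzoic acid (4 equiv)
Product: 18 5,7,4'-tri-O-benzyl-3-O-[3,4,5-tris(benzyloxy)benzoyl]epiafzelechin-(4β→8)-5,7,3',4'-tetra-O-benzyl-3-O-[3,4,5-tris(benzyloxy)benzoyl]epicatechin
Conditions: DCC (4 equiv), DMAP, CH2Cl2, rt → 40 °C
Reagents that add atoms: none
Why: Steglich esterification with DMAP as acyl-transfer catalyst should acylate both secondary 3-hydroxyls, the hindered upper one included, with retention at C3 since only O–H bonds react.

Step 11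
Reactants: 18 trideca-O-benzyl digallate
Product: 19 epiafzelechin 3-O-gallate-(4β→8)-epicatechin 3-O-gallate (CNP0291968.1)
Conditions: H2 (1 atm), Pd(OH)2/C, THF/MeOH/H2O, rt
Reagents that add atoms: none
Why: Hydrogenolysis of the thirteen benzyl ethers on Pd(OH)2/C under neutral conditions should leave the two gallate esters, the pyran C–O bonds and the interflavan bond intact.

Compound list
1 | 1,3,5-trifluorobenzene | Fc1cc(F)cc(F)c1 | starting material
2 | 1,3-bis(benzyloxy)-5-fluorobenzene | Fc1cc(OCc2ccccc2)cc(OCc2ccccc2)c1 | intermediate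
3 | [2,4-bis(benzyloxy)-6-fluorophenyl]lithium | [Li]c1c(F)cc(OCc2ccccc2)cc1OCc1ccccc1 | intermediate
4 | 2,4-bis(benzyloxy)-6-fluorobenzaldehyde | O=Cc1c(F)cc(OCc2ccccc2)cc1OCc1ccccc1 | intermediate
5 | 1,5-bis(benzyloxy)-2-ethynyl-3-fluorobenzene | C#Cc1c(F)cc(OCc2ccccc2)cc1OCc1ccccc1 | intermediate
6 | 4-(benzyloxy)benzaldehyde | O=Cc1ccc(OCc2ccccc2)cc1 | starting material
7 | ethyl{[2,4-bis(benzyloxy)-6-fluorophenyl]ethynyl}zinc | CC[Zn]C#Cc1c(F)cc(OCc2ccccc2)cc1OCc1ccccc1 | intermediate
8 | (R)-3-[2,4-bis(benzyloxy)-6-fluorophenyl]-1-[4-(benzyloxy)phenyl]prop-2-yn-1-ol | O[C@@H](C#Cc1c(F)cc(OCc2ccccc2)cc1OCc1ccccc1)c1ccc(OCc2ccccc2)cc1 | intermediate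
9 | (S,Z)-3-[2,4-bis(benzyloxy)-6-fluorophenyl]-1-[4-(benzyloxy)phenyl]prop-2-en-1-ol | O[C@@H](/C=C\c1c(F)cc(OCc2ccccc2)cc1OCc1ccccc1)c1ccc(OCc2ccccc2)cc1 | intermediate
10 | (R)-[4-(benzyloxy)phenyl]{(2S,3R)-3-[2,4-bis(benzyloxy)-6-fluorophenyl]oxiran-2-yl}methanol | O(Cc1ccccc1)c1ccc(cc1)[C@@H](O)[C@@H]1O[C@@H]1c1c(F)cc(OCc2ccccc2)cc1OCc1ccccc1 | intermediate
11 | potassium alkoxide of 10 | O(Cc1ccccc1)c1ccc(cc1)[C@@H]([O-])[C@@H]1O[C@@H]1c1c(F)cc(OCc2ccccc2)cc1OCc1ccccc1.[K+] | intermediate
12 | (2R,3R,4R)-5,7-bis(benzyloxy)-2-[4-(benzyloxy)phenyl]-3,4-epoxychromane (oxirane cis to the 2-aryl group) | O(Cc1ccccc1)c1ccc(cc1)[C@H]1Oc2cc(OCc3ccccc3)cc(OCc3ccccc3)c2[C@H]2O[C@@H]12 | intermediate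
13 | (2R,3R,4S)-5,7-bis(benzyloxy)-2-[4-(benzyloxy)phenyl]-4-(2-ethoxyethoxy)chroman-3-ol | O(Cc1ccccc1)c1ccc(cc1)[C@H]1Oc2cc(OCc3ccccc3)cc(OCc3ccccc3)c2[C@H](OCCOCC)[C@H]1O | intermediate
14 | (−)-epicatechin (2R,3R) | O[C@@H]1Cc2c(O)cc(O)cc2O[C@@H]1c1ccc(O)c(O)c1 | starting material
15 | 5,7,3',4'-tetra-O-benzyl-(−)-epicatechin | O[C@@H]1Cc2c(OCc3ccccc3)cc(OCc3ccccc3)cc2O[C@@H]1c1ccc(OCc2ccccc2)c(OCc2ccccc2)c1 | intermediate
16 | 5,7,4'-tri-O-benzylepiafzelechin-(4β→8)-5,7,3',4'-tetra-O-benzylepicatechin | O[C@@H]1[C@@H](c2c(OCc3ccccc3)cc(OCc3ccccc3)c3c2O[C@H](c2ccc(OCc4ccccc4)c(OCc4ccccc4)c2)[C@H](O)C3)c2c(OCc3ccccc3)cc(OCc3ccccc3)cc2O[C@@H]1c1ccc(OCc2ccccc2)cc1 | intermediate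
17 | 3,4,5-tris(benzyloxy)benzoic acid | OC(=O)c1cc(OCc2ccccc2)c(OCc2ccccc2)c(OCc2ccccc2)c1 | starting material
18 | trideca-O-benzyl derivative of 19 (both 3-O-[3,4,5-tris(benzyloxy)benzoyl] esters) | O=C(O[C@@H]1[C@@H](c2c(OCc3ccccc3)cc(OCc3ccccc3)c3c2O[C@H](c2ccc(OCc4ccccc4)c(OCc4ccccc4)c2)[C@H](OC(=O)c2cc(OCc4ccccc4)c(OCc4ccccc4)c(OCc4ccccc4)c2)C3)c2c(OCc3ccccc3)cc(OCc3ccccc3)cc2O[C@@H]1c1ccc(OCc2ccccc2)cc1)c1cc(OCc2ccccc2)c(OCc2ccccc2)c(OCc2ccccc2)c1 | intermediate
19 | epiafzelechin 3-O-gallate-(4β→8)-epicatechin 3-O-gallate (CNP0291968.1) | O=C(O[C@@H]1[C@@H](c2c(O)cc(O)c3c2O[C@H](c2ccc(O)c(O)c2)[C@H](OC(=O)c2cc(O)c(O)c(O)c2)C3)c2c(O)cc(O)cc2O[C@@H]1c1ccc(O)cc1)c1cc(O)c(O)c(O)c1 | target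

Total step count: 11. Longest linear sequence: 10 steps (steps 1–7 and 9–11, from 1,3,5-trifluorobenzene); step 8 is a one-step side branch.

Steps most likely to fail

Step 7 (key ring closure with trapping in the same flask). Fluoride displacement may be slower than base-induced degradation of the oxirane (Payne isomerisation followed by intermolecular opening and oligomerisation), and a hydride shift in the C4 cation may outrun capture by the alcohol. The fallback sets out from 9 and comes back at 13, closing ring C before any oxirane is present. KH in DMF should close the same O1–C8a bond on the allylic alkoxide of 9 to give (S)-5,7-bis(benzyloxy)-2-[4-(benzyloxy)phenyl]-2H-chromene F1. Hydroboration–oxidation (BH3·THF; NaOH, H2O2) anti to the 2-aryl group should give the 2,3-trans alcohol (2R,3S)-5,7-bis(benzyloxy)-2-[4-(benzyloxy)phenyl]chroman-3-ol F2. Dess–Martin oxidation gives (2R)-5,7-bis(benzyloxy)-2-[4-(benzyloxy)phenyl]chroman-3-one F3, and LiBH(s-Bu)3 at −78 °C should reduce it to the 2,3-cis alcohol (2R,3R)-5,7-bis(benzyloxy)-2-[4-(benzyloxy)phenyl]chroman-3-ol F4. DDQ with 2-ethoxyethanol in CH2Cl2 should then oxidise C4 on the face anti to the 2-aryl group and return to 13.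

Step 9 (interflavan bond). Self-condensation of 13 through its own ring A, attack through C6 of 15, or further alkylation of the product by re-ionised material may compete. The fallback sets out from 13 and comes back at 16. Benzyl mercaptan with catalytic BF3·OEt2 in CH2Cl2 at −40 °C should exchange the C4 ether for the thioether (2R,3S,4S)-4-(benzylsulfanyl)-5,7-bis(benzyloxy)-2-[4-(benzyloxy)phenyl]chroman-3-ol F5. Thiophilic activation with AgBF4 in THF at 0 °C in the presence of 15 then forms the 4β→8 bond without a Lewis acid that could re-ionise the product, and returns to 16.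

Step 6 (directed epoxidation). Facial selectivity may be poor if acetone weakens the hydrogen-bond direction, and the carbinol may be over-oxidised. The fallback sets out from 9 and comes back at 10, replacing substrate direction by catalyst control. TBSCl and imidazole give (S,Z)-tert-butyl{3-[2,4-bis(benzyloxy)-6-fluorophenyl]-1-[4-(benzyloxy)phenyl]prop-2-enyloxy}dimethylsilane F6. Jacobsen–Katsuki epoxidation of this cis-alkene, with chloro[N,N'-bis(3,5-di-tert-butylsalicylidene)cyclohexane-1,2-diaminato]manganese (the antipode that matches the required face) and buffered NaOCl in CH2Cl2 at 0 °C, should give the tert-butyldimethylsilyl ether of 10 F7. TBAF in THF then returns to 10.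

Further compounds
F1 | step 7 | (S)-5,7-bis(benzyloxy)-2-[4-(benzyloxy)phenyl]-2H-chromene | O(Cc1ccccc1)c1ccc(cc1)[C@H]1Oc2cc(OCc3ccccc3)cc(OCc3ccccc3)c2C=C1
F2 | step 7 | (2R,3S)-5,7-bis(benzyloxy)-2-[4-(benzyloxy)phenyl]chroman-3-ol (2,3-trans) | O(Cc1ccccc1)c1ccc(cc1)[C@H]1Oc2cc(OCc3ccccc3)cc(OCc3ccccc3)c2C[C@@H]1O
F3 | step 7 | (2R)-5,7-bis(benzyloxy)-2-[4-(benzyloxy)phenyl]chroman-3-one | O(Cc1ccccc1)c1ccc(cc1)[C@H]1Oc2cc(OCc3ccccc3)cc(OCc3ccccc3)c2CC1=O
F4 | step 7 | (2R,3R)-5,7-bis(benzyloxy)-2-[4-(benzyloxy)phenyl]chroman-3-ol (2,3-cis; 5,7,4'-tri-O-benzylepiafzelechin) | O(Cc1ccccc1)c1ccc(cc1)[C@H]1Oc2cc(OCc3ccccc3)cc(OCc3ccccc3)c2C[C@H]1O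
F5 | step 9 | (2R,3S,4S)-4-(benzylsulfanyl)-5,7-bis(benzyloxy)-2-[4-(benzyloxy)phenyl]chroman-3-ol | O[C@@H]1[C@@H](SCc2ccccc2)c2c(OCc3ccccc3)cc(OCc3ccccc3)cc2O[C@@H]1c1ccc(OCc2ccccc2)cc1
F6 | step 6 | tert-butyldimethylsilyl ether of 9 | CC(C)(C)[Si](C)(C)O[C@@H](/C=C\c1c(F)cc(OCc2ccccc2)cc1OCc1ccccc1)c1ccc(OCc2ccccc2)cc1
F7 | step 6 | tert-butyldimethylsilyl ether of 10 | O(Cc1ccccc1)c1ccc(cc1)[C@@H](O[Si](C)(C)C(C)(C)C)[C@@H]1O[C@@H]1c1c(F)cc(OCc2ccccc2)cc1OCc1ccccc1
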